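## Structural features

The target is a cis-fused decalin (eremophilane numbering: ring A = C1–C5 and C10, ring B = C5–C10) whose rings share the C5–C10 bond; C5 is a methyl-bearing quaternary carbon and H10 lies on the same face as that methyl. Ring A carries four contiguous stereocentres, C3 (α-angeloyloxy), C4 (β-methyl), C5 (β-methyl) and C10 (βH): the two methyls are cis and the C3 oxygen is trans to both. Ring B holds the C8 ketone between two epimerisable centres, C7 (β-isopropenyl) and C9 (β-senecioyloxy). In the chair that places C4 axial on ring B, the C5 methyl, the isopropenyl group and the C9 ester are all equatorial, so both centres have the thermodynamically preferred configuration. The fragile groups are the angelate (Z to E isomerisation with base, nucleophiles or heat), the β,γ-unsaturated ketone (migration of the C11–C12 double bond to C7–C11), the α-acyloxy ketone (acyl shift, reductive C–O cleavage), and two different enoates that must go onto two secondary hydroxyls in a fixed order. The real difficulty is the ring A stereotetrad with its quaternary centre in one absolute sense, followed by annulation of ring B without loss of the C10 configuration. The key step exploits the fact that C3, C4, C5 and C10 sit on one six-membered ring whose other two carbons (C1, C2) are unfunctionalised: ring A is a cyclohexene retron, the cis C4/C5 methyls map onto E-2-methylbut-2-enal, the C3 oxygen can travel as silicon, and C6 and C9 emerge as cis one-carbon handles on C5 and C10 for ring B.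

## Logic of the disconnections

29 ⇒ 26 + 27. The C3–O acyl bond is cut first. The angelate is the group most prone to isomerise, so it should meet no reagent after its introduction; 26 has only one free hydroxyl because O9 is already acylated. The forward step must acylate a secondary alcohol without a nucleophilic catalyst and without base strong enough to touch C7.

26 ⇒ 25 ⇒ 24. After the O3–Si bond, the C6–H and C7–H bonds are cut (retro conjugate reduction). This replaces the C7 stereocentre and the deconjugated isopropenyl group by a planar cross-conjugated dienone that an aldol condensation can deliver. The forward step must put hydride on C6 only, spare the senecioate, and protonate the dienolate at C7 (not C12) on the α face.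

24 ⇒ 22. The C6=C7 bond is cut (retro aldol condensation), opening ring B. C6 is then the non-enolisable formyl group that the cycloaddition leaves on C5, and C7 is the doubly activated methylene of a β,γ-unsaturated ketone. The bicycle becomes ring A with two cis side chains. The forward step must enolise toward C7 only, under conditions the α-acyloxy ketone tolerates.

22 ⇒ 20 ⇒ 12 + 16 + 17, and 16 ⇒ 13 + 14. The C8–C9 bond and the O9–acyl bond are cut, with ketone and aldehyde carried as dithiane and acetal. C9 is a carbinol carbon next to a carbonyl, the retron of an acyl anion addition to an aldehyde; one fragment brings C7, C8 and C11–C13, and O9 appears as an alkoxide that can be acylated at once. The side chain on C10 shrinks to a formyl group. The forward step needs Felkin–Anh control (9R) on an epimerisable aldehyde and acylation of a hindered alkoxide.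

12 ⇒ 11 ⇒ 10 ⇒ 8. The O3–Si ether bond is removed, C9 returns to the alcohol level, and the C3–O bond is exchanged for C3–Si while O9 regains its silyl group. Silicon is an inert stand-in for oxygen that passes through the cycloaddition and is oxidised with retention. The forward steps must oxidise silicon without acid (the acetal is present) and oxidise the primary alcohol beside a free secondary one.

8 ⇒ 7 ⇒ 6. The acetal C–O bonds and the C1–H/C2–H bonds are removed, returning to the cyclohexene aldehyde. The formyl group must be hidden from peroxide, from O9 (lactol) and from the organolithium, and the allylsilane double bond must go before any acid is used. The only demand is chemoselective hydrogenation.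

6 ⇒ 4 + 5. The C3–C4 and C5–C10 bonds are cut (retro [4+2]). One operation clears all four ring A stereocentres and the quaternary carbon and leaves two achiral, planar components. The forward step must control regiochemistry (C10 to C5), endo orientation and the enal face. The diene must carry a silyl group that survives a cationic Lewis acid and can later be oxidised without electrophiles, hence benzyl on silicon (fluoride-labile) rather than phenyl, which would need acid, bromine or a mercury salt with peracid. Its oxygen must carry a group that survives the Lewis acid and the acidic acetalisation, hence tert-butyldiphenylsilyl.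

4 ⇒ 2 + 3, and 2 ⇒ 1. The C–Si bond (retro hydrosilylation) and the O–Si bond are cut. The new E vinylsilane comes from syn addition to a terminal alkyne, while the other E alkene is bought. The forward step needs β-(E) regioselectivity.

## Other disconnections considered

Alternative 1: The cut is C5–C6 of ring B, traced back through a [3,3] shift to the bridged carbinol A1, whose bicyclo[2.2.2]octene core would come from a dearomatised-phenol cycloaddition followed by vinyl addition. In the forward key step the potassium alkoxide of A1 (KH, 18-crown-6) undergoes an anionic oxy-Cope rearrangement to the cis-decalin A2.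
- In its favour: the rearrangement is stereospecific, so the quaternary C5 and the cis fusion follow from the bicycle without any selectivity question; on these two centres it is the equal of the chosen plan.
- Better than the chosen plan: C8 (ketone), C9 (as ketal) and a saturated C6 arrive with the skeleton, so no acyl anion addition and no dienone reduction are needed, and the ketal blocks enolisation toward C9.
- Against it here: the key step has no absolute control, so A1 must be resolved or made by an asymmetric cycloaddition.
- Only C5 and C10 are set. C3 and C4 would have to come from hydroboration of the C3=C4 alkene of A2, where borane must approach from the face of C6 on a cis-decalin whose two faces are both flanked at C5.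
- C9 must be taken from a ketal to one carbinol configuration by regio- and stereoselective reduction, and the isopropenyl group is still missing.
- Comparison: the mechanism is as predictable as the cycloaddition, but it fixes two centres against four, and the number of operations after the key step should be at least as large.

Alternative 2: The cuts are C6–C7 and C4–C5, leading to the acyclic β-keto ester A3 in which the C5–C10 bond already exists. In the forward key step Mn(OAc)3 oxidises A3 to the C7 radical, which closes ring B by 6-endo attack on C6; the tertiary C5 radical then closes ring A by 6-exo attack on the C4 vinyl group, giving A4 after hydrogen abstraction at C15.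
- Better than the chosen plan: two rings and two C–C bonds form in one step, and A4 already carries oxygen at C3, C8 and C9 and the C11 carbon, so the sequence after the key step is shorter.
- Against it here: A3 needs three stereocentres (C3, C9, C10) built in an open chain before the key step.
- The radical cascade must set C5 (cis fusion), C4 and C7 under substrate control only, with no strong bias toward the cis-fused, cis-dimethyl arrangement.
- The primary C15 radical must end by hydrogen abstraction rather than oxidation to an exocyclic alkene.
- Turning the ester into isopropenyl beside the C8 ketone raises enolisation and dehydration-regiochemistry problems.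
- Comparison: the total length should be similar but front-loaded, and the stereochemical outcome is less predictable than a catalyst-controlled pericyclic step.

Alternative 3: The cut is C1–C10, leading to the achiral cyclohexadienone aldehyde A5, reachable by alkylative dearomatisation of a para-substituted phenol. In the forward key step a chiral triazolylidene carbene (triazolium salt, KN(SiMe3)2) converts the C1 aldehyde into an acyl anion equivalent that adds to one enantiotopic β-carbon, giving the cis-fused dione A6.
- Equal to the chosen plan: the step is catalytic, enantioselective and starts from achiral material.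
- Better for ring B: A6 already contains ring B with its C8 carbonyl and a C6–C7 enone for later work at C7.
- Against it here: A6 has only C5 and C10; the C3 oxygen is absent, the C4 methyl is an exocyclic methylene that needs face-selective hydrogenation, and the C1 ketone is superfluous and must be removed beside the C8 enone.
- C9 oxygenation and C7 isopropenylation also remain.
- Six-membered ring closure in this reaction type is less established than five-membered closure.
- Comparison: it sets two centres against four and its post-key-step sequence should be clearly longer.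

Key step: step 3

Remark on notation: eremophilane numbering is kept for all intermediates. α and β are the faces of the usual drawing (C10 above C5, ring A on the left); in ring A intermediates C6 and C9 are the α substituents on C5 and C10, and both methyls and H10 are β.

Remark on the chemistry: the catalyst antipode in step 3 is assigned from the formyl C–H···O binding model for α-substituted enals, worked out by hand and not checked against a reported absolute configuration; the mirror-image catalyst is equally accessible.

Remark on the structures: the stereodescriptors of 6 at C3, C4, C5 and C10 were compared atom by atom with those of 29 and agree; they are those of the endo adduct of an E enal and an E,E diene, so the skeleton of the adduct needs no correction. Only the substituents on silicon and the oxygen protecting group of the diene were changed.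

## Steps

Step 1
Reactants: 1 (E)-pent-2-en-4-yn-1-ol
Product: 2 (E)-tert-butyl(pent-2-en-4-yn-1-yloxy)diphenylsilane
Conditions: TBDPSCl, imidazole, CH2Cl2, 0 °C → rt
Reagents that add atoms: tert-butyl(chloro)diphenylsilane, CC(C)(C)[Si](Cl)(c1ccccc1)c1ccccc1
Why: Standard O-silylation of a primary allylic alcohol; the bulky acid-stable ether is chosen because it must pass the Lewis acid of step 3 and the acidic acetalisation of step 5 and then leave together with benzyl in step 6.

Step 2
Reactants: 2 (E)-tert-butyl(pent-2-en-4-yn-1-yloxy)diphenylsilane; 3 benzyldimethylsilane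
Product: 4 (1E,3E)-1-(benzyldimethylsilyl)-5-(tert-butyldiphenylsilyloxy)penta-1,3-diene
Conditions: Pt2[(CH2=CHSiMe2)2O]3 (0.1 mol%), P(t-Bu)3 (0.2 mol%), THF, 0 °C → rt
Reagents that add atoms: none
Why: Platinum-catalysed hydrosilylation of a terminal alkyne: syn addition of Si–H with silicon on the terminal carbon gives the β-(E)-vinylsilane, the bulky phosphine suppressing the α-isomer; the existing E alkene is untouched, so the E,E diene should result.

Step 3
Reactants: 4 (1E,3E)-1-(benzyldimethylsilyl)-5-(tert-butyldiphenylsilyloxy)penta-1,3-diene; 5 (E)-2-methylbut-2-enal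
Product: 6 3α-(benzyldimethylsilyl)-5α-formyl-4β,5β-dimethyl-10α-(tert-butyldiphenylsilyloxymethyl)cyclohex-1-ene (ring A; formyl carbon = C6; CH2O carbon = C9; H10 β)
Conditions: (R)-B-(o-tolyl)oxazaborolidine from (R)-α,α-diphenylprolinol (20 mol%), HN(SO2CF3)2 (18 mol%), CH2Cl2, −78 → −20 °C
Reagents that add atoms: none
Why: The cationic boron binds the formyl oxygen of 5 (formyl C–H···O contact to the ring oxygen) and holds the s-trans enal over one C-phenyl group so that one face of C4=C5 is open; 4 then adds suprafacially in a concerted, asynchronous [4+2] in which the C3–C4 bond to the β-carbon is more advanced than C5–C10. The closest known reaction type is the oxazaborolidinium-catalysed enantioselective Diels–Alder reaction of α-substituted enals with 1-substituted acyclic dienes. Ring A closes in this single intermolecular cycloaddition, both ring bonds coming from one six-electron transition state. C4 and C5 take their cis methyls stereospecifically from the E geometry of 5, and C3 and C10 take their cis relationship from the E,E geometry of 4. The endo orientation of the boron-bound formyl group places C6 cis to C9 and to silicon, which fixes C5 relative to C10 and C3. The absolute sense comes from the catalyst: the (R)-antipode should expose the face of C5 from which methyl, formyl and C4 run counterclockwise, as 29 requires. The step needs regioselection (C10 to C5), which rests on the larger HOMO coefficient at the terminus remote from the alkyl group, silicon being nearly neutral as a director. It also needs endo selection, which an acyclic diene (no bridge to clash with the α-methyl) and the coordinated formyl group should secure.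

Step 4
Reactants: 6 3α-(benzyldimethylsilyl)-5α-formyl-4β,5β-dimethyl-10α-(tert-butyldiphenylsilyloxymethyl)cyclohex-1-ene
Product: 7 3α-(benzyldimethylsilyl)-5α-formyl-4β,5β-dimethyl-10α-(tert-butyldiphenylsilyloxymethyl)cyclohexane
Conditions: H2 (1 atm), 5% Pd/C, EtOAc, rt
Reagents that add atoms: none
Why: Heterogeneous hydrogenation of the cis-disubstituted ring alkene; removing the allylsilane double bond before any acid is used prevents protodesilylation, and the hindered formyl group, the Si–benzyl bond and the silyl ether should not be reduced; no stereocentre is created.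

Step 5
Reactants: 7 3α-(benzyldimethylsilyl)-5α-formyl-4β,5β-dimethyl-10α-(tert-butyldiphenylsilyloxymethyl)cyclohexane
Product: 8 3α-(benzyldimethylsilyl)-5α-(dimethoxymethyl)-4β,5β-dimethyl-10α-(tert-butyldiphenylsilyloxymethyl)cyclohexane
Conditions: HC(OMe)3, MeOH, PPTS (cat.), rt → 40 °C
Reagents that add atoms: trimethyl orthoformate, COC(OC)OC
Why: Acid-catalysed acetalisation with the orthoformate as water scavenger; the formyl group on quaternary C5 cannot enolise, and the acetal hides C6 from peroxide (step 6), from lactol formation with O9 and from the organolithium of step 10.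

Step 6
Reactants: 8 3α-(benzyldimethylsilyl)-5α-(dimethoxymethyl)-4β,5β-dimethyl-10α-(tert-butyldiphenylsilyloxymethyl)cyclohexane
Product: 10 3α-hydroxy-10α-(hydroxymethyl)-5α-(dimethoxymethyl)-4β,5β-dimethylcyclohexane, via silanol diol 9 (not isolated)
Conditions: Bu4NF (4 equiv), THF, 0 °C → rt; then KHCO3, 30% H2O2, MeOH, rt → 40 °C
Reagents that add atoms: hydrogen peroxide, OO
Why: Fluoride forms a pentacoordinate siliconate that expels benzyl (protonated to toluene) and at the same time removes the O9 silyl ether; silanol 9 then undergoes Tamao oxidation, the C3–Si bond migrating to oxygen with retention, so the 3α-oxygen is set; the medium stays basic and the acetal should survive.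

Step 7
Reactants: 10 3α-hydroxy-10α-(hydroxymethyl)-5α-(dimethoxymethyl)-4β,5β-dimethylcyclohexane
Product: 11 3α-hydroxy-10α-formyl-5α-(dimethoxymethyl)-4β,5β-dimethylcyclohexane (new formyl carbon = C9)
Conditions: [Cu(MeCN)4]OTf (5 mol%), 2,2'-bipyridine (5 mol%), TEMPO (5 mol%), N-methylimidazole (10 mol%), air, MeCN, rt
Reagents that add atoms: none
Why: Copper/nitroxyl aerobic oxidation is selective for the unhindered primary alcohol over the secondary C3 hydroxyl and runs near neutrality, so C10 (α to the new aldehyde) should not epimerise; lactonisation through a C3–O/C9 lactol would need a bridged boat and is disfavoured.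

Step 8
Reactants: 11 3α-hydroxy-10α-formyl-5α-(dimethoxymethyl)-4β,5β-dimethylcyclohexane
Product: 12 3α-(tert-butyldimethylsilyloxy)-10α-formyl-5α-(dimethoxymethyl)-4β,5β-dimethylcyclohexane
Conditions: TBSOTf, 2,6-lutidine, CH2Cl2, −78 °C
Reagents that add atoms: tert-butyldimethylsilyl trifluoromethanesulfonate, CC(C)(C)[Si](C)(C)OS(=O)(=O)C(F)(F)F
Why: Silylation with a silyl triflate and a hindered pyridine is fast at low temperature, which should leave the acetal and the epimerisable aldehyde untouched; the ether protects O3 until the last step.

Step 9
Reactants: 13 1,3-dithiane; 14 3-chloro-2-methylprop-1-ene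
Product: 16 2-(2-methylprop-2-en-1-yl)-1,3-dithiane, via 2-lithio-1,3-dithiane 15 (not isolated)
Conditions: n-BuLi, THF, −30 °C; then 14, −78 °C → rt
Reagents that add atoms: none
Why: Corey–Seebach alkylation: the sulfur-stabilised carbanion 15 displaces the allylic chloride by SN2.

Step 10
Reactants: 12 3α-(tert-butyldimethylsilyloxy)-10α-formyl-5α-(dimethoxymethyl)-4β,5β-dimethylcyclohexane; 16 2-(2-methylprop-2-en-1-yl)-1,3-dithiane; 17 3-methylbut-2-enoyl chloride
Product: 20 (9R)-9-(3-methylbut-2-enoyloxy) adduct in which C9 links C10 of ring A to C2 of the 2-(2-methylprop-2-en-1-yl)-1,3-dithiane (dithiane C2 = C8), via lithiated dithiane 18 (not isolated), via lithium alkoxide 19 (not isolated)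
Conditions: 16, n-BuLi, THF, −30 °C; 12, −78 °C; then 17, −78 → 0 °C
Reagents that add atoms: none
Why: Corey–Seebach acyl anion addition: 18 attacks the aldehyde anti to the quaternary C5 (Felkin–Anh; C5 large, C1 medium, H small), which sets C9 as R, the configuration that becomes 9β and equatorial in ring B; acylating alkoxide 19 in the same flask installs the senecioate, so O9 needs no protecting group.

Step 11
Reactants: 20 (9R)-9-(3-methylbut-2-enoyloxy) dithiane acetal
Product: 22 (9R)-keto aldehyde: 5α-formyl ring A carrying on C10 the chain C9H(O-senecioyl)–C8(=O)–C7H2–C11(CH3)=C12H2, via keto acetal 21 (not isolated)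
Conditions: PhI(OCOCF3)2, MeCN/H2O (9:1), 0 °C → rt
Reagents that add atoms: water, O
Why: Oxidative dethioacetalisation: the hypervalent iodine reagent activates sulfur and water releases the ketone within minutes without touching the two alkenes; the trifluoroacetic acid set free then hydrolyses the dimethyl acetal in the same medium, and the secondary silyl ether should tolerate this dilute acid.

Step 12
Reactants: 22 (9R)-keto aldehyde
Product: 24 3α-(tert-butyldimethylsilyloxy)-9β-(3-methylbut-2-enoyloxy)-10βH-eremophila-6,11-dien-8-one, via aldol 23 (not isolated)
Conditions: TsOH·H2O (10 mol%), benzene, 60 °C, 4 Å molecular sieves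
Reagents that add atoms: none
Why: Acid-catalysed intramolecular aldol condensation (6-enolendo-exo-trig): the conjugated dienol of the β,γ-unsaturated ketone attacks the non-enolisable C6 aldehyde through C7 (attack through C12 would need an eight-membered ring) and aldol 23 loses water to the cross-conjugated dienone; acid leaves the α-acyloxy ketone intact, and any enolisation toward C9 returns the pseudo-equatorial 9β ester.

Step 13
Reactants: 24 3α-(tert-butyldimethylsilyloxy)-9β-(3-methylbut-2-enoyloxy)-10βH-eremophila-6,11-dien-8-one
Product: 25 3α-(tert-butyldimethylsilyloxy)-9β-(3-methylbut-2-enoyloxy)-7β-isopropenyl-10βH-eremophil-11-en-8-one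
Conditions: [(Ph3P)CuH]6 (0.5 equiv), H2O (5 equiv), degassed benzene, rt
Reagents that add atoms: none
Why: Conjugate reduction by the phosphine copper hydride: hydride adds to C6, the β-carbon of the enone, much faster than to the β,β-disubstituted senecioate or the isolated alkene; water protonates the dienolate at its α-carbon C7 (the kinetic site, which keeps the C11–C12 double bond out of conjugation), axially from the α face, to give the equatorial 7β-isopropenyl group, which is also the thermodynamically preferred epimer.

Step 14
Reactants: 25 3α-(tert-butyldimethylsilyloxy)-9β-(3-methylbut-2-enoyloxy)-7β-isopropenyl-10βH-eremophil-11-en-8-one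
Product: 26 3α-hydroxy-9β-(3-methylbut-2-enoyloxy)-7β-isopropenyl-10βH-eremophil-11-en-8-one
Conditions: HF·pyridine, pyridine, THF, 0 °C → rt
Reagents that add atoms: none
Why: Fluoride cleavage of the secondary silyl ether under buffered, weakly acidic conditions, which avoid enolisation of the ketone, migration of the C11–C12 double bond and acyl shift of the C9 ester.

Step 15
Reactants: 26 3α-hydroxy-9β-(3-methylbut-2-enoyloxy)-7β-isopropenyl-10βH-eremophil-11-en-8-one; 27 (Z)-2-methylbut-2-enoic acid (angelic acid)
Product: 29 3α-[(Z)-2-methylbut-2-enoyloxy]-9β-(3-methylbut-2-enoyloxy)-7β-isopropenyl-10βH-eremophil-11-en-8-one (CNP0375730.2), via mixed anhydride 28 (not isolated)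
Conditions: 27, 2,4,6-trichlorobenzoyl chloride, Et3N (1 equiv), toluene, rt; then 26, 75 °C
Reagents that add atoms: none
Why: Yamaguchi-type esterification without a nucleophilic catalyst: the C3 hydroxyl attacks mixed anhydride 28 at the less hindered angeloyl carbonyl; without 4-(dimethylamino)pyridine or free amine the Z geometry should be retained and C7 should not epimerise.

## Compound list

1 | (E)-pent-2-en-4-yn-1-ol | OC/C=C/C#C | starting material
2 | (E)-tert-butyl(pent-2-en-4-yn-1-yloxy)diphenylsilane | C#C/C=C/CO[Si](c1ccccc1)(c1ccccc1)C(C)(C)C | intermediate
3 | benzyldimethylsilane | C[SiH](C)Cc1ccccc1 | starting material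
4 | (1E,3E)-1-(benzyldimethylsilyl)-5-(tert-butyldiphenylsilyloxy)penta-1,3-diene | C[Si](C)(Cc1ccccc1)/C=C/C=C/CO[Si](c1ccccc1)(c1ccccc1)C(C)(C)C | intermediate
5 | (E)-2-methylbut-2-enal (tiglic aldehyde) | C/C=C(\C)C=O | starting material
6 | 3α-(benzyldimethylsilyl)-5α-formyl-4β,5β-dimethyl-10α-(tert-butyldiphenylsilyloxymethyl)cyclohex-1-ene | O=C[C@@]1(C)[C@H](C=C[C@@H]([Si](C)(C)Cc2ccccc2)[C@@H]1C)CO[Si](c1ccccc1)(c1ccccc1)C(C)(C)C | intermediate
7 | 3α-(benzyldimethylsilyl)-5α-formyl-4β,5β-dimethyl-10α-(tert-butyldiphenylsilyloxymethyl)cyclohexane | O=C[C@@]1(C)[C@H](CC[C@@H]([Si](C)(C)Cc2ccccc2)[C@@H]1C)CO[Si](c1ccccc1)(c1ccccc1)C(C)(C)C | intermediate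
8 | 3α-(benzyldimethylsilyl)-5α-(dimethoxymethyl)-4β,5β-dimethyl-10α-(tert-butyldiphenylsilyloxymethyl)cyclohexane | COC(OC)[C@@]1(C)[C@H](CC[C@@H]([Si](C)(C)Cc2ccccc2)[C@@H]1C)CO[Si](c1ccccc1)(c1ccccc1)C(C)(C)C | intermediate
9 | 3α-(hydroxydimethylsilyl)-10α-(hydroxymethyl)-5α-(dimethoxymethyl)-4β,5β-dimethylcyclohexane | COC(OC)[C@@]1(C)[C@H](CC[C@@H]([Si](C)(C)O)[C@@H]1C)CO | intermediate
10 | 3α-hydroxy-10α-(hydroxymethyl)-5α-(dimethoxymethyl)-4β,5β-dimethylcyclohexane | COC(OC)[C@@]1(C)[C@H](CC[C@@H](O)[C@@H]1C)CO | intermediate
11 | 3α-hydroxy-10α-formyl-5α-(dimethoxymethyl)-4β,5β-dimethylcyclohexane | COC(OC)[C@@]1(C)[C@H](CC[C@@H](O)[C@@H]1C)C=O | intermediate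
12 | 3α-(tert-butyldimethylsilyloxy)-10α-formyl-5α-(dimethoxymethyl)-4β,5β-dimethylcyclohexane | COC(OC)[C@@]1(C)[C@H](CC[C@@H](O[Si](C)(C)C(C)(C)C)[C@@H]1C)C=O | intermediate
13 | 1,3-dithiane | C1CSCSC1 | starting material
14 | 3-chloro-2-methylprop-1-ene | CC(=C)CCl | starting material
15 | 2-lithio-1,3-dithiane | [Li]C1SCCCS1 | intermediate
16 | 2-(2-methylprop-2-en-1-yl)-1,3-dithiane | CC(=C)CC1SCCCS1 | intermediate
17 | 3-methylbut-2-enoyl chloride | CC(C)=CC(Cl)=O | starting material
18 | 2-lithio-2-(2-methylprop-2-en-1-yl)-1,3-dithiane | [Li]C1(CC(C)=C)SCCCS1 | intermediate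
19 | lithium (9R)-alkoxide of the dithiane adduct of 12 | COC(OC)[C@@]1(C)[C@H](CC[C@@H](O[Si](C)(C)C(C)(C)C)[C@@H]1C)[C@@H](O[Li])C2(CC(C)=C)SCCCS2 | intermediate
20 | (9R)-9-(3-methylbut-2-enoyloxy) dithiane acetal (C8 = dithiane C2) | COC(OC)[C@@]1(C)[C@H](CC[C@@H](O[Si](C)(C)C(C)(C)C)[C@@H]1C)[C@@H](OC(=O)C=C(C)C)C2(CC(C)=C)SCCCS2 | intermediate
21 | (9R)-keto acetal (C8 ketone, C6 dimethyl acetal) | COC(OC)[C@@]1(C)[C@H](CC[C@@H](O[Si](C)(C)C(C)(C)C)[C@@H]1C)[C@@H](OC(=O)C=C(C)C)C(=O)CC(C)=C | intermediate
22 | (9R)-keto aldehyde (C8 ketone, C6 aldehyde) | O=C[C@@]1(C)[C@H](CC[C@@H](O[Si](C)(C)C(C)(C)C)[C@@H]1C)[C@@H](OC(=O)C=C(C)C)C(=O)CC(C)=C | intermediate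
23 | 6-hydroxy-3α-(tert-butyldimethylsilyloxy)-9β-(3-methylbut-2-enoyloxy)-10βH-eremophil-11-en-8-one (C6/C7 epimer mixture) | C=C(C)C1C(O)[C@@]2(C)[C@H](CC[C@@H](O[Si](C)(C)C(C)(C)C)[C@@H]2C)[C@@H](OC(=O)C=C(C)C)C1=O | intermediate
24 | 3α-(tert-butyldimethylsilyloxy)-9β-(3-methylbut-2-enoyloxy)-10βH-eremophila-6,11-dien-8-one | C=C(C)C1=C[C@@]2(C)[C@H](CC[C@@H](O[Si](C)(C)C(C)(C)C)[C@@H]2C)[C@@H](OC(=O)C=C(C)C)C1=O | intermediate
25 | 3α-(tert-butyldimethylsilyloxy)-9β-(3-methylbut-2-enoyloxy)-7β-isopropenyl-10βH-eremophil-11-en-8-one | C=C(C)[C@H]1C[C@@]2(C)[C@H](CC[C@@H](O[Si](C)(C)C(C)(C)C)[C@@H]2C)[C@@H](OC(=O)C=C(C)C)C1=O | intermediate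
26 | 3α-hydroxy-9β-(3-methylbut-2-enoyloxy)-7β-isopropenyl-10βH-eremophil-11-en-8-one | C=C(C)[C@H]1C[C@@]2(C)[C@H](CC[C@@H](O)[C@@H]2C)[C@@H](OC(=O)C=C(C)C)C1=O | intermediate
27 | (Z)-2-methylbut-2-enoic acid (angelic acid) | C/C=C(/C)C(=O)O | starting material
28 | (Z)-2-methylbut-2-enoic 2,4,6-trichlorobenzoic anhydride | C/C=C(/C)C(=O)OC(=O)c1c(Cl)cc(Cl)cc1Cl | intermediate
29 | 3α-[(Z)-2-methylbut-2-enoyloxy]-9β-(3-methylbut-2-enoyloxy)-7β-isopropenyl-10βH-eremophil-11-en-8-one (CNP0375730.2) | C=C(C)[C@H]1C[C@@]2(C)[C@H](CC[C@@H](OC(=O)/C(C)=C\C)[C@@H]2C)[C@@H](OC(=O)C=C(C)C)C1=O | target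

## Step count and least certain steps

Total step count: 15. Longest linear sequence: 14 steps (steps 1–8 and 10–15); step 9 is a one-step side branch.

Step 3 (key step). The cycloaddition may be too slow at temperatures the catalyst tolerates, because a trisubstituted enal meets a 1,4-disubstituted diene. Regiocontrol may also leak, since the alkyl terminus carries an oxygen and is a weaker director than methyl. The endo preference or the facial selectivity may fall short, and the facial sense may be opposite to the binding model, in which case the mirror-image catalyst is used. Fallback, from 4 and 5 back to 6: the cycloaddition is run with the achiral Lewis acid Me2AlCl (CH2Cl2, −78 °C), which should give 6 together with its mirror-image adduct F1 as the racemate. Condensation of the formyl group with (1R,2R)-N,N'-dimethyl-1,2-diphenylethane-1,2-diamine (Et2O, molecular sieves) converts the pair into the aminal F2 and its diastereomer F3. These are separated by chromatography, and F2 is hydrolysed with cold dilute aqueous oxalic acid to return 6. Enantiocontrol is thus moved from catalysis to resolution.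

Step 10. Acylation of the hindered lithium alkoxide may stall, with retro-addition on warming. The acid chloride may react through a vinylketene with loss of conjugation, and Felkin–Anh control or the C10 configuration may erode through enolisation of the aldehyde. Fallback, from 12 and 16 back to 20: the addition is quenched with aqueous NH4Cl and the (9R)-carbinol F4 is isolated and purified, which also removes any C9 epimer. It is then esterified with 3-methylbut-2-enoic acid by carbodiimide coupling (DCC, catalytic DMAP, CH2Cl2) to give 20.

Step 12. Ring closure onto the neopentyl-type aldehyde may be slow, so that acid-promoted loss of the C3 silyl ether or double-bond migration competes. Fallback, from 22 back to 24: kinetic enolisation at C7 with LiN(SiMe3)2 (THF, −78 °C) gives the aldol 23, which is isolated. Its C6 hydroxyl is converted into the mesylate F5 (MsCl, Et3N), and DBU then eliminates by an E1cB path to 24.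

Step 13. Protonation of the dienolate may occur on the β face or at C12, and hydride delivery to the hindered C6 may be slow enough for attack on the senecioate to compete. Fallback, from 24 back to 25: the crude ketone, containing the 7α-isopropenyl epimer F6, is treated briefly with catalytic DBU in toluene at rt. Re-protonation of the dienolate at C7 is faster than at C12, so the mixture should drain into the all-equatorial 25 before conjugation sets in; stereocontrol is moved from kinetic protonation to equilibration.

Step 15. The angeloyl group may isomerise to tigloyl under amine and heat, and the C7 centre may epimerise or the C11–C12 double bond may migrate. Fallback, from 26 back to 29: the C3 hydroxyl is acylated with 2-[bis(2,2,2-trifluoroethoxy)phosphoryl]propanoic acid (DCC, CH2Cl2) to the phosphonopropanoate F7. The Z double bond is then built on the substrate by Still–Gennari olefination with acetaldehyde (KN(SiMe3)2, 18-crown-6, THF, −78 °C). The phosphonate is far more acidic than the ketone and the Z selectivity is kinetic, so 29 should form without passing through a free angeloyl donor.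

## Further compounds

F1 | step 3 | enantiomer of 6 (formed with 6 as the racemate) | O=C[C@]1(C)[C@@H](C=C[C@H]([Si](C)(C)Cc2ccccc2)[C@H]1C)CO[Si](c1ccccc1)(c1ccccc1)C(C)(C)C
F2 | step 3 | (4R,5R)-1,3-dimethyl-4,5-diphenylimidazolidin-2-yl aminal of 6 | CN1[C@H](c2ccccc2)[C@@H](c2ccccc2)N(C)C1[C@@]3(C)[C@H](C=C[C@@H]([Si](C)(C)Cc4ccccc4)[C@@H]3C)CO[Si](c5ccccc5)(c6ccccc6)C(C)(C)C
F3 | step 3 | (4R,5R)-1,3-dimethyl-4,5-diphenylimidazolidin-2-yl aminal of F1 | CN1[C@H](c2ccccc2)[C@@H](c2ccccc2)N(C)C1[C@]3(C)[C@@H](C=C[C@H]([Si](C)(C)Cc4ccccc4)[C@H]3C)CO[Si](c5ccccc5)(c6ccccc6)C(C)(C)C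
F4 | step 10 | (9R)-9-hydroxy dithiane acetal (free carbinol corresponding to 20) | COC(OC)[C@@]1(C)[C@H](CC[C@@H](O[Si](C)(C)C(C)(C)C)[C@@H]1C)[C@@H](O)C2(CC(C)=C)SCCCS2
F5 | step 12 | C6 methanesulfonate of aldol 23 (C6/C7 epimer mixture) | C=C(C)C1C(OS(C)(=O)=O)[C@@]2(C)[C@H](CC[C@@H](O[Si](C)(C)C(C)(C)C)[C@@H]2C)[C@@H](OC(=O)C=C(C)C)C1=O
F6 | step 13 | 7α-isopropenyl epimer of 25 | C=C(C)[C@@H]1C[C@@]2(C)[C@H](CC[C@@H](O[Si](C)(C)C(C)(C)C)[C@@H]2C)[C@@H](OC(=O)C=C(C)C)C1=O
F7 | step 15 | 3α-O-{2-[bis(2,2,2-trifluoroethoxy)phosphoryl]propanoyl} derivative of 26 (epimer mixture at the phosphonate carbon) | C=C(C)[C@H]1C[C@@]2(C)[C@H](CC[C@@H](OC(=O)C(C)P(=O)(OCC(F)(F)F)OCC(F)(F)F)[C@@H]2C)[C@@H](OC(=O)C=C(C)C)C1=O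
A1 | alternative 1 | 3,3-dimethoxy-5,6-dimethyl-2-vinylbicyclo[2.2.2]oct-5-en-2-ol (vinyl syn to the C5=C6 bridge) | C=C[C@]1(O)C(OC)(OC)[C@H]2CC[C@@H]1C(C)=C2C
A2 | alternative 1 | cis-fused 9,9-dimethoxyeremophil-3-en-8-one | C1C[C@@]2(C)[C@H](CCC=C2C)C(OC)(OC)C1=O
A3 | alternative 2 | methyl 8-(tert-butyldimethylsilyloxy)-4-(methoxymethoxy)-3-oxo-5-(prop-1-en-2-yl)dec-9-enoate (eremophilane C3, C9, C10 configured as in A4) | COC(=O)CC(=O)[C@H](OCOC)[C@@H](CC[C@@H](O[Si](C)(C)C(C)(C)C)C=C)C(C)=C
A4 | alternative 2 | cis-fused methyl 8-oxo-9-(methoxymethoxy)-3-(tert-butyldimethylsilyloxy)eremophilane-7-carboxylate | COC(=O)[C@H]1C[C@@]2(C)[C@H](CC[C@@H](O[Si](C)(C)C(C)(C)C)[C@@H]2C)[C@@H](OCOC)C1=O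
A5 | alternative 3 | 4-methyl-4-(5-oxopent-1-en-2-yl)cyclohexa-2,5-dien-1-one | C=C(CCC=O)C1(C)C=CC(=O)C=C1
A6 | alternative 3 | cis-fused 5-methyl-4-methylene-eremophil-6-ene-1,8-dione core | C1=C[C@@]2(C)[C@H](C(=O)CCC2=C)CC1=O
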